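**Plan**

- Locants: chromene O1, C2–C8a; cyclohexene C1'–C6' (C1' quaternary, C2' methine, C3'=C4'). The retrosynthesis first removes the methoxymethyl group on O5, then opens the pyran ring at O1–C8a. This aryl ether bond joins the oxygen on quaternary C2 to the fully substituted benzene carbon C8a across the cis C3=C4 alkene, and that feature allows a palladium-catalysed closure from a tertiary alkoxide and an aryl bromide.
- Further cuts: C3=C4 back to the alkyne, C4–C4a (Sonogashira), the side-chain bond C2–CH2 (alkylation of a lactic acid dioxolanone enolate, whose carboxyl carbon becomes C3), and C1'–C2' plus C5'–C6' of the cyclohexene (Diels–Alder).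
- Forward order: cyclohexene ring (steps 1–5), side chain grown to the iodide and joined to the lactate unit (6–9), alkyne made (10–12), arene prepared and attached (13–17), alkyne half-reduced (18), pyran ring closed last (19), phenol freed (20).
- Stereochemistry: C1' and C2' from a catalyst-controlled exo Diels–Alder reaction; C2 from (S)-lactic acid by self-regeneration of the stereocentre; the Z alkene from syn semi-hydrogenation.

Key step: step 19

Remark: the catalyst antipode in step 2 is chosen from the known facial preference of this oxazaborolidinium class with methacrolein; the (R)-prolinol-derived catalyst is assumed to lead to (1R,2R)-4, and its mirror image would be used if the sense proved opposite.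

**Route**

Step 1
Reactants: 1 (E)-3-methylpent-3-en-2-one
Product: 2 triisopropyl{[(3E)-3-methylpenta-1,3-dien-2-yl]oxy}silane
Conditions: i-Pr3SiOTf, Et3N, CH2Cl2, 0 °C
Reagents that add atoms: triisopropylsilyl trifluoromethanesulfonate, CC(C)[Si](OS(=O)(=O)C(F)(F)F)(C(C)C)C(C)C
Why: Soft enolisation of the methyl ketone (enol silylation with a silyl triflate and an amine) removes an acetyl proton and should give the cross-conjugated 2-silyloxy diene with the E trisubstituted alkene unchanged.

Step 2
Reactants: 2 triisopropyl{[(3E)-3-methylpenta-1,3-dien-2-yl]oxy}silane; 3 methacrolein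
Product: 4 (1R,2R)-1,2,3-trimethyl-4-[(triisopropylsilyl)oxy]cyclohex-3-ene-1-carbaldehyde
Conditions: B-(o-tolyl)oxazaborolidine from (R)-α,α-diphenylprolinol (15 mol %), Tf2NH (12 mol %), CH2Cl2, −78 → −40 °C
Reagents that add atoms: none
Why: Enantioselective Diels–Alder reaction under chiral oxazaborolidinium catalysis, in which the silyloxy group (para director) and the terminal methyl (ortho director) both place the formyl-bearing carbon next to the methyl-bearing diene terminus, the catalyst shields one face of the bound enal and so sets C1', and the exo-formyl transition state expected for a 2-substituted acrolein meeting a diene with a bulky 2-silyloxy group and a 3-methyl group sets C2' with its methyl cis to the C1' methyl.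

Step 3
Reactants: 4 (1R,2R)-1,2,3-trimethyl-4-[(triisopropylsilyl)oxy]cyclohex-3-ene-1-carbaldehyde
Product: 5 triisopropyl{[(3S,4S)-4-ethenyl-2,3,4-trimethylcyclohex-1-en-1-yl]oxy}silane
Conditions: Ph3PCH3Br, KOt-Bu, THF, 0 °C → rt
Reagents that add atoms: methyltriphenylphosphonium bromide, C[P+](c1ccccc1)(c1ccccc1)c1ccccc1.[Br-]
Why: Wittig methylenation of a non-enolisable aldehyde, to which the silyl enol ether and both stereocentres are inert.

Step 4
Reactants: 5 triisopropyl{[(3S,4S)-4-ethenyl-2,3,4-trimethylcyclohex-1-en-1-yl]oxy}silane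
Product: 6 (3S,4S)-4-ethenyl-2,3,4-trimethylcyclohex-1-en-1-yl trifluoromethanesulfonate
Conditions: CsF, PhNTf2, DME, rt
Reagents that add atoms: N-phenylbis(trifluoromethanesulfonimide), FC(F)(F)S(=O)(=O)N(c1ccccc1)S(=O)(=O)C(F)(F)F
Why: Fluoride-induced desilylation releases the regiodefined enolate, which PhNTf2 traps on oxygen (silyl enol ether to enol triflate exchange), so the double bond stays at C3'=C4' as fixed by the cycloaddition.

Step 5
Reactants: 6 (3S,4S)-4-ethenyl-2,3,4-trimethylcyclohex-1-en-1-yl trifluoromethanesulfonate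
Product: 7 (5S,6R)-5-ethenyl-1,5,6-trimethylcyclohex-1-ene
Conditions: Pd(OAc)2 (5 mol %), PPh3, HCO2H, Bu3N, DMF, 60 °C; the volatile product is handled as a concentrated solution
Reagents that add atoms: none
Why: Palladium-catalysed formate reduction of an enol triflate (oxidative addition, decarboxylation of formate to a hydride, reductive elimination) replaces the triflate by hydrogen without moving the alkene, and an intramolecular Heck reaction with the vinyl group is excluded because it would create a bridgehead alkene.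

Step 6
Reactants: 7 (5S,6R)-5-ethenyl-1,5,6-trimethylcyclohex-1-ene
Product: 9 2-[(1S,2S)-1,2,3-trimethylcyclohex-3-en-1-yl]ethan-1-ol, via B-alkyl-9-borabicyclononane 8 (not isolated)
Conditions: 9-BBN, THF, 0 °C → rt; then NaOH, H2O2, H2O, 0 °C → rt
Reagents that add atoms: hydrogen peroxide, OO
Why: Brown hydroboration–oxidation, in which 9-BBN adds anti-Markovnikov to the monosubstituted vinyl group much faster than to the trisubstituted ring alkene and alkaline peroxide then replaces boron by hydroxyl.

Step 7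
Reactants: 9 2-[(1S,2S)-1,2,3-trimethylcyclohex-3-en-1-yl]ethan-1-ol
Product: 10 (5S,6S)-5-(2-iodoethyl)-1,5,6-trimethylcyclohex-1-ene
Conditions: I2, PPh3, imidazole, CH2Cl2, 0 °C → rt
Reagents that add atoms: iodine, II
Why: Appel-type iodination converts the unhindered primary alcohol into the iodide by SN2 displacement of an alkoxyphosphonium group under neutral conditions.

Step 8
Reactants: 11 (S)-lactic acid
Product: 12 (2S,5S)-2-tert-butyl-5-methyl-1,3-dioxolan-4-one
Conditions: t-BuCHO, TsOH (cat.), H2SO4 (cat.), pentane, reflux, Dean–Stark; cis isomer purified by low-temperature crystallisation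
Reagents that add atoms: pivalaldehyde, CC(C)(C)C=O
Why: Acid-catalysed acetalisation with azeotropic removal of water (Seebach dioxolanone formation) stores the lactic acid configuration in a new acetal centre, the cis (2S,5S) isomer being the favoured one.

Step 9
Reactants: 12 (2S,5S)-2-tert-butyl-5-methyl-1,3-dioxolan-4-one; 10 (5S,6S)-5-(2-iodoethyl)-1,5,6-trimethylcyclohex-1-ene
Product: 14 (2S,5R)-2-tert-butyl-5-methyl-5-{2-[(1S,2S)-1,2,3-trimethylcyclohex-3-en-1-yl]ethyl}-1,3-dioxolan-4-one, via lithium dioxolanone enolate 13 (not isolated)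
Conditions: LiN(i-Pr)2, THF, −78 °C; then 10, DMPU, −78 → −30 °C
Reagents that add atoms: none
Why: Seebach enolate alkylation with self-regeneration of the stereocentre, in which the planar enolate keeps the acetal centre and the iodide approaches the face opposite the tert-butyl group, so the new chain takes the place of the former hydrogen and the future chromene C2 is set.

Step 10
Reactants: 14 (2S,5R)-2-tert-butyl-5-methyl-5-{2-[(1S,2S)-1,2,3-trimethylcyclohex-3-en-1-yl]ethyl}-1,3-dioxolan-4-one
Product: 15 (2R)-2-methyl-4-[(1S,2S)-1,2,3-trimethylcyclohex-3-en-1-yl]butane-1,2-diol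
Conditions: LiAlH4, THF, 0 °C → rt
Reagents that add atoms: none
Why: Hydride reduction of the lactone-type acetal turns the carbonyl into the primary alcohol and releases the tertiary hydroxyl, with the ring alkene and the quaternary carbinol untouched.

Step 11
Reactants: 15 (2R)-2-methyl-4-[(1S,2S)-1,2,3-trimethylcyclohex-3-en-1-yl]butane-1,2-diol
Product: 16 (2R)-2-hydroxy-2-methyl-4-[(1S,2S)-1,2,3-trimethylcyclohex-3-en-1-yl]butanal
Conditions: SO3·pyridine, DMSO, i-Pr2NEt, CH2Cl2, 0 °C; used crude
Reagents that add atoms: none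
Why: Parikh–Doering oxidation (activated DMSO) oxidises only the primary hydroxyl, since the tertiary one has no carbinol hydrogen.

Step 12
Reactants: 16 (2R)-2-hydroxy-2-methyl-4-[(1S,2S)-1,2,3-trimethylcyclohex-3-en-1-yl]butanal
Product: 17 (3R)-3-methyl-5-[(1S,2S)-1,2,3-trimethylcyclohex-3-en-1-yl]pent-1-yn-3-ol
Conditions: dimethyl (1-diazo-2-oxopropyl)phosphonate, K2CO3, MeOH, 0 °C → rt
Reagents that add atoms: dimethyl (1-diazo-2-oxopropyl)phosphonate, COP(=O)(OC)C(=[N+]=[N-])C(C)=O
Why: Ohira–Bestmann variant of the Seyferth–Gilbert homologation converts the aldehyde into the terminal alkyne under mild base, and the quaternary α-carbon cannot epimerise.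

Step 13
Reactants: 18 2,3,4-trimethoxybenzaldehyde
Product: 20 2,3,4-trimethoxyphenol, via 2,3,4-trimethoxyphenyl formate 19 (not isolated)
Conditions: mCPBA, CH2Cl2, 0 °C → rt; NaHCO3 wash; then K2CO3 (cat.), MeOH, rt
Reagents that add atoms: 3-chloroperoxybenzoic acid, OOC(=O)c1cccc(Cl)c1
Why: Baeyer–Villiger (Dakin-type) oxidation, in which the electron-rich aryl group migrates to oxygen to give the aryl formate that is then methanolysed to the phenol.

Step 14
Reactants: 20 2,3,4-trimethoxyphenol
Product: 21 1,2,3-trimethoxy-4-(methoxymethoxy)benzene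
Conditions: MeOCH2Cl, i-Pr2NEt, CH2Cl2, 0 °C → rt
Reagents that add atoms: chloromethyl methyl ether, COCCl
Why: O-alkylation of the phenol (Williamson-type) installs an acetal protecting group that also serves as the directing group for the next step.

Step 15
Reactants: 21 1,2,3-trimethoxy-4-(methoxymethoxy)benzene
Product: 23 1-iodo-3,4,5-trimethoxy-2-(methoxymethoxy)benzene, via ortho-lithiated arene 22 (not isolated)
Conditions: n-BuLi, THF, 0 °C; then I2, −78 °C → rt
Reagents that add atoms: iodine, II
Why: Directed ortho-metalation, in which the methoxymethoxy group, a stronger director than methoxy, guides butyllithium to its only free ortho position and iodine quenches the aryllithium there.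

Step 16
Reactants: 23 1-iodo-3,4,5-trimethoxy-2-(methoxymethoxy)benzene
Product: 24 1-bromo-2-iodo-4,5,6-trimethoxy-3-(methoxymethoxy)benzene
Conditions: NBS, MeCN, 0 °C → rt
Reagents that add atoms: N-bromosuccinimide, BrN1C(=O)CCC1=O
Why: Electrophilic aromatic bromination at the single remaining ring position, which is activated by one ortho and one para methoxy group.

Step 17
Reactants: 24 1-bromo-2-iodo-4,5,6-trimethoxy-3-(methoxymethoxy)benzene; 17 (3R)-3-methyl-5-[(1S,2S)-1,2,3-trimethylcyclohex-3-en-1-yl]pent-1-yn-3-ol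
Product: 25 (3R)-1-[2-bromo-3,4,5-trimethoxy-6-(methoxymethoxy)phenyl]-3-methyl-5-[(1S,2S)-1,2,3-trimethylcyclohex-3-en-1-yl]pent-1-yn-3-ol
Conditions: PdCl2(PPh3)2 (5 mol %), CuI (10 mol %), Et3N, THF, degassed, 40 °C
Reagents that add atoms: none
Why: Sonogashira coupling takes place at the C–I bond, whose oxidative addition to zerovalent palladium is much faster than that of the neighbouring C–Br bond, and it tolerates the free tertiary propargylic alcohol.

Step 18
Reactants: 25 (3R)-1-[2-bromo-3,4,5-trimethoxy-6-(methoxymethoxy)phenyl]-3-methyl-5-[(1S,2S)-1,2,3-trimethylcyclohex-3-en-1-yl]pent-1-yn-3-ol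
Product: 26 (1Z,3R)-1-[2-bromo-3,4,5-trimethoxy-6-(methoxymethoxy)phenyl]-3-methyl-5-[(1S,2S)-1,2,3-trimethylcyclohex-3-en-1-yl]pent-1-en-3-ol
Conditions: H2 (1 atm), Pd/CaCO3 poisoned with Pb(OAc)2, quinoline, EtOAc, rt
Reagents that add atoms: none
Why: Lindlar semi-hydrogenation delivers both hydrogens to the same face of the alkyne on the poisoned palladium surface and so gives the Z alkene, while the aryl bromide and the trisubstituted ring alkene are not reduced.

Step 19
Reactants: 26 (1Z,3R)-1-[2-bromo-3,4,5-trimethoxy-6-(methoxymethoxy)phenyl]-3-methyl-5-[(1S,2S)-1,2,3-trimethylcyclohex-3-en-1-yl]pent-1-en-3-ol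
Product: 27 (2R)-6,7,8-trimethoxy-5-(methoxymethoxy)-2-methyl-2-{2-[(1S,2S)-1,2,3-trimethylcyclohex-3-en-1-yl]ethyl}-2H-chromene
Conditions: Pd(OAc)2 (5 mol %), 2-(di-tert-butylphosphino)-1,1'-binaphthyl (6 mol %), Cs2CO3, toluene, 70 °C
Reagents that add atoms: none
Why: Zerovalent palladium bearing the bulky, electron-rich phosphine inserts into the C8a–Br bond, the cesium alkoxide of the C2 carbinol replaces bromide on divalent palladium to give a seven-membered aryl(alkoxo)palladium chelate, and C–O reductive elimination forms O1–C8a and returns the catalyst. The closest known reaction is the Buchwald-type intramolecular etherification of aryl bromides with tethered alcohols, tertiary ones included. The six-membered pyran ring is closed by aryl–oxygen bond formation at the ring-fusion carbon through reductive elimination from the palladacycle, not by attack on a saturated carbon, so no stereocentre is formed and C2 keeps its lactate-derived R configuration because none of its bonds is broken. The step needs C–O coupling to win over hydrodebromination and β-hydride pathways: the tertiary alkoxide has no hydrogen on the carbinol carbon, and the hindered ligand speeds up reductive elimination. It also needs hydroxyl and bromide on the same side of the alkene, which the Z geometry from step 18 provides, and the methoxymethyl ether keeps the C5 oxygen from competing as a phenoxide.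

Step 20
Reactants: 27 (2R)-6,7,8-trimethoxy-5-(methoxymethoxy)-2-methyl-2-{2-[(1S,2S)-1,2,3-trimethylcyclohex-3-en-1-yl]ethyl}-2H-chromene
Product: 28 (2R)-6,7,8-trimethoxy-2-methyl-2-{2-[(1S,2S)-1,2,3-trimethylcyclohex-3-en-1-yl]ethyl}-2H-chromen-5-ol
Conditions: HCl (3 M aq., few equiv.), MeOH, rt
Reagents that add atoms: none
Why: Acid-catalysed acetal cleavage (methanolysis of the phenolic methoxymethyl ether) frees the C5 phenol under conditions too mild to ionise the chromene or move the ring alkene.

**Compound list**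

1 | (E)-3-methylpent-3-en-2-one | C/C=C(\C)C(C)=O | starting material
2 | triisopropyl{[(3E)-3-methylpenta-1,3-dien-2-yl]oxy}silane | C/C=C(\C)C(=C)O[Si](C(C)C)(C(C)C)C(C)C | intermediate
3 | methacrolein (2-methylprop-2-enal) | CC(=C)C=O | starting material
4 | (1R,2R)-1,2,3-trimethyl-4-[(triisopropylsilyl)oxy]cyclohex-3-ene-1-carbaldehyde | O=C[C@]1(C)CCC(O[Si](C(C)C)(C(C)C)C(C)C)=C(C)[C@H]1C | intermediate
5 | triisopropyl{[(3S,4S)-4-ethenyl-2,3,4-trimethylcyclohex-1-en-1-yl]oxy}silane | C=C[C@]1(C)CCC(O[Si](C(C)C)(C(C)C)C(C)C)=C(C)[C@H]1C | intermediate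
6 | (3S,4S)-4-ethenyl-2,3,4-trimethylcyclohex-1-en-1-yl trifluoromethanesulfonate | C=C[C@]1(C)CCC(OS(=O)(=O)C(F)(F)F)=C(C)[C@H]1C | intermediate
7 | (5S,6R)-5-ethenyl-1,5,6-trimethylcyclohex-1-ene | C=C[C@]1(C)CCC=C(C)[C@H]1C | intermediate
8 | 9-{2-[(1R,2S)-1,2,3-trimethylcyclohex-3-en-1-yl]ethyl}-9-borabicyclo[3.3.1]nonane | B1(CC[C@]2(C)CCC=C(C)[C@H]2C)C3CCCC1CCC3 | intermediate
9 | 2-[(1S,2S)-1,2,3-trimethylcyclohex-3-en-1-yl]ethan-1-ol | OCC[C@]1(C)CCC=C(C)[C@H]1C | intermediate
10 | (5S,6S)-5-(2-iodoethyl)-1,5,6-trimethylcyclohex-1-ene | ICC[C@]1(C)CCC=C(C)[C@H]1C | intermediate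
11 | (S)-lactic acid | C[C@H](O)C(O)=O | starting material
12 | (2S,5S)-2-tert-butyl-5-methyl-1,3-dioxolan-4-one | C[C@@H]1O[C@H](C(C)(C)C)OC1=O | intermediate
13 | lithium (2S)-2-tert-butyl-5-methyl-1,3-dioxol-4-olate | CC1=C(O[Li])O[C@@H](C(C)(C)C)O1 | intermediate
14 | (2S,5R)-2-tert-butyl-5-methyl-5-{2-[(1S,2S)-1,2,3-trimethylcyclohex-3-en-1-yl]ethyl}-1,3-dioxolan-4-one | C[C@]1(CC[C@]2(C)CCC=C(C)[C@H]2C)O[C@H](C(C)(C)C)OC1=O | intermediate
15 | (2R)-2-methyl-4-[(1S,2S)-1,2,3-trimethylcyclohex-3-en-1-yl]butane-1,2-diol | C[C@](CC[C@]1(C)CCC=C(C)[C@H]1C)(O)CO | intermediate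
16 | (2R)-2-hydroxy-2-methyl-4-[(1S,2S)-1,2,3-trimethylcyclohex-3-en-1-yl]butanal | C[C@](CC[C@]1(C)CCC=C(C)[C@H]1C)(O)C=O | intermediate
17 | (3R)-3-methyl-5-[(1S,2S)-1,2,3-trimethylcyclohex-3-en-1-yl]pent-1-yn-3-ol | C#C[C@](C)(O)CC[C@]1(C)CCC=C(C)[C@H]1C | intermediate
18 | 2,3,4-trimethoxybenzaldehyde | COc1ccc(C=O)c(OC)c1OC | starting material
19 | 2,3,4-trimethoxyphenyl formate | COc1ccc(OC=O)c(OC)c1OC | intermediate
20 | 2,3,4-trimethoxyphenol | COc1ccc(O)c(OC)c1OC | intermediate
21 | 1,2,3-trimethoxy-4-(methoxymethoxy)benzene | COCOc1ccc(OC)c(OC)c1OC | intermediate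
22 | [3,4,5-trimethoxy-2-(methoxymethoxy)phenyl]lithium | COCOc1c([Li])cc(OC)c(OC)c1OC | intermediate
23 | 1-iodo-3,4,5-trimethoxy-2-(methoxymethoxy)benzene | COCOc1c(I)cc(OC)c(OC)c1OC | intermediate
24 | 1-bromo-2-iodo-4,5,6-trimethoxy-3-(methoxymethoxy)benzene | COCOc1c(I)c(Br)c(OC)c(OC)c1OC | intermediate
25 | (3R)-1-[2-bromo-3,4,5-trimethoxy-6-(methoxymethoxy)phenyl]-3-methyl-5-[(1S,2S)-1,2,3-trimethylcyclohex-3-en-1-yl]pent-1-yn-3-ol | COCOc1c(C#C[C@](C)(O)CC[C@]2(C)CCC=C(C)[C@H]2C)c(Br)c(OC)c(OC)c1OC | intermediate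
26 | (1Z,3R)-1-[2-bromo-3,4,5-trimethoxy-6-(methoxymethoxy)phenyl]-3-methyl-5-[(1S,2S)-1,2,3-trimethylcyclohex-3-en-1-yl]pent-1-en-3-ol | COCOc1c(/C=C\[C@](C)(O)CC[C@]2(C)CCC=C(C)[C@H]2C)c(Br)c(OC)c(OC)c1OC | intermediate
27 | (2R)-6,7,8-trimethoxy-5-(methoxymethoxy)-2-methyl-2-{2-[(1S,2S)-1,2,3-trimethylcyclohex-3-en-1-yl]ethyl}-2H-chromene | COc1c(OCOC)c2c(c(OC)c1OC)O[C@](C)(CC[C@]1(C)CCC=C(C)[C@H]1C)C=C2 | intermediate
28 | (2R)-6,7,8-trimethoxy-2-methyl-2-{2-[(1S,2S)-1,2,3-trimethylcyclohex-3-en-1-yl]ethyl}-2H-chromen-5-ol | COc1c(O)c2c(c(OC)c1OC)O[C@](C)(CC[C@]1(C)CCC=C(C)[C@H]1C)C=C2 | target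

**Count**

Total steps: 20. Longest linear sequence: 15 steps (1–7, 9–12, 17–20); steps 8 and 13–16 are on side branches.

**Steps most likely to fail**

Step 2. The cycloaddition may not follow the exo-formyl course: the catalyst-bound formyl group may instead sit under the diene, which would place the C1' and C2' methyl groups trans, or the face selectivity may erode. The fallback exchanges the roles of the two α-substituents of the dienophile, so that the endo course becomes the productive one.
- It sets out from diene 2, which is combined with 4-[(4-methoxyphenyl)methoxy]-2-methylidenebutanal F1, prepared from 4-[(4-methoxybenzyl)oxy]butanal by α-methylenation with aqueous formaldehyde and pyrrolidinium propionate.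
- With the mirror-image (S)-prolinol-derived oxazaborolidinium catalyst, the endo adduct (1R,2R)-1-{2-[(4-methoxybenzyl)oxy]ethyl}-2,3-dimethyl-4-[(triisopropylsilyl)oxy]cyclohex-3-ene-1-carbaldehyde F2 should carry the formyl group cis to the C2' methyl.
- CsF and PhNTf2 should convert it into (3R,4R)-4-formyl-4-{2-[(4-methoxybenzyl)oxy]ethyl}-2,3-dimethylcyclohex-1-en-1-yl trifluoromethanesulfonate F3.
- Reduction with Pd(OAc)2, PPh3, HCO2H and Bu3N should give (1R,2R)-1-{2-[(4-methoxybenzyl)oxy]ethyl}-2,3-dimethylcyclohex-3-ene-1-carbaldehyde F4.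
- Wolff–Kishner reduction (N2H4·H2O, KOH, diethylene glycol, 200 °C) turns the formyl group into the C1' methyl of 1-methoxy-4-({2-[(1S,2S)-1,2,3-trimethylcyclohex-3-en-1-yl]ethoxy}methyl)benzene F5.
- DDQ in CH2Cl2 with pH 7 buffer removes the 4-methoxybenzyl group, and the route is rejoined at alcohol 9.

Step 19. Oxidative addition into the hindered, electron-rich C8a–Br bond may be slow, so that hydrodebromination or catalyst decay outruns C–O reductive elimination. The fallback leaves palladium for a copper-mediated Ullmann-type etherification on a more reactive halide.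
- It sets out from bromide 26, which undergoes aromatic halogen exchange (CuI, NaI, trans-N,N'-dimethylcyclohexane-1,2-diamine, dioxane, 110 °C) to (1Z,3R)-1-[2-iodo-3,4,5-trimethoxy-6-(methoxymethoxy)phenyl]-3-methyl-5-[(1S,2S)-1,2,3-trimethylcyclohex-3-en-1-yl]pent-1-en-3-ol F6.
- F6 is closed with CuI, 3,4,7,8-tetramethyl-1,10-phenanthroline and Cs2CO3 in toluene at 110 °C, which forms the same O1–C8a bond and rejoins the route at 27.

Step 9. SN2 attack on the unactivated primary iodide may be too slow for the thermally fragile enolate, which decomposes on warming before it is alkylated. The fallback replaces the alkylation by an aldol addition and a deoxygenation.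
- It sets out from alcohol 9, which Dess–Martin periodinane oxidises to 2-[(1S,2S)-1,2,3-trimethylcyclohex-3-en-1-yl]acetaldehyde F7.
- Enolate 13 (from 12, LiN(i-Pr)2, THF, −78 °C) adds to F7 from the face opposite the tert-butyl group to give (2S,5R)-2-tert-butyl-5-{1-hydroxy-2-[(1S,2S)-1,2,3-trimethylcyclohex-3-en-1-yl]ethyl}-5-methyl-1,3-dioxolan-4-one F8, as a mixture at the carbinol carbon, which is of no consequence.
- 1,1'-Thiocarbonyldiimidazole and DMAP give (2S,5R)-2-tert-butyl-5-{1-[(1H-imidazol-1-ylcarbonothioyl)oxy]-2-[(1S,2S)-1,2,3-trimethylcyclohex-3-en-1-yl]ethyl}-5-methyl-1,3-dioxolan-4-one F9.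
- Barton–McCombie deoxygenation (Bu3SnH, AIBN, toluene, 90 °C, high stannane concentration to outrun radical cyclisation onto the ring alkene) rejoins the route at 14.

**Further compounds**

F1 | step 2 | 4-[(4-methoxyphenyl)methoxy]-2-methylidenebutanal | C=C(CCOCc1ccc(OC)cc1)C=O
F2 | step 2 | (1R,2R)-1-{2-[(4-methoxybenzyl)oxy]ethyl}-2,3-dimethyl-4-[(triisopropylsilyl)oxy]cyclohex-3-ene-1-carbaldehyde | COc1ccc(COCC[C@]2(C=O)CCC(O[Si](C(C)C)(C(C)C)C(C)C)=C(C)[C@H]2C)cc1
F3 | step 2 | (3R,4R)-4-formyl-4-{2-[(4-methoxybenzyl)oxy]ethyl}-2,3-dimethylcyclohex-1-en-1-yl trifluoromethanesulfonate | COc1ccc(COCC[C@]2(C=O)CCC(OS(=O)(=O)C(F)(F)F)=C(C)[C@H]2C)cc1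
F4 | step 2 | (1R,2R)-1-{2-[(4-methoxybenzyl)oxy]ethyl}-2,3-dimethylcyclohex-3-ene-1-carbaldehyde | COc1ccc(COCC[C@]2(C=O)CCC=C(C)[C@H]2C)cc1
F5 | step 2 | 1-methoxy-4-({2-[(1S,2S)-1,2,3-trimethylcyclohex-3-en-1-yl]ethoxy}methyl)benzene | COc1ccc(COCC[C@]2(C)CCC=C(C)[C@H]2C)cc1
F6 | step 19 | (1Z,3R)-1-[2-iodo-3,4,5-trimethoxy-6-(methoxymethoxy)phenyl]-3-methyl-5-[(1S,2S)-1,2,3-trimethylcyclohex-3-en-1-yl]pent-1-en-3-ol | COCOc1c(/C=C\[C@](C)(O)CC[C@]2(C)CCC=C(C)[C@H]2C)c(I)c(OC)c(OC)c1OC
F7 | step 9 | 2-[(1S,2S)-1,2,3-trimethylcyclohex-3-en-1-yl]acetaldehyde | O=CC[C@]1(C)CCC=C(C)[C@H]1C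
F8 | step 9 | (2S,5R)-2-tert-butyl-5-{1-hydroxy-2-[(1S,2S)-1,2,3-trimethylcyclohex-3-en-1-yl]ethyl}-5-methyl-1,3-dioxolan-4-one | C[C@]1(C(O)C[C@]2(C)CCC=C(C)[C@H]2C)O[C@H](C(C)(C)C)OC1=O
F9 | step 9 | (2S,5R)-2-tert-butyl-5-{1-[(1H-imidazol-1-ylcarbonothioyl)oxy]-2-[(1S,2S)-1,2,3-trimethylcyclohex-3-en-1-yl]ethyl}-5-methyl-1,3-dioxolan-4-one | C[C@]1(C(OC(=S)n2ccnc2)C[C@]3(C)CCC=C(C)[C@H]3C)O[C@H](C(C)(C)C)OC1=O
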